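**Plan**

- Target numbering used in the text: ring C1 (carries =CH2), C2, C3, C4 (CHMe), C5 (quaternary), C6, C7=C8, C9=C10 (CO2Me); C11 = CH2 on C5, C12 = carbinol carbon.
- Retrosynthesis: the C7=C8–C9=C10 diene inside the ten-membered ring is the retron of a cyclobutene 4π ring opening. Re-forming the C7–C10 σ-bond gives a trans-fused bicyclo[6.2.0]dec-9-ene (eight-membered ring C10–C1–…–C7 plus cyclobutene C7–C8=C9–C10).
- The cyclobutene is cut at C7–C8 and C9–C10 (1,2-dichloroethene + eight-membered 2-carbomethoxy enone). The side chain is cut at C12–furyl and the C12–O acyl bond, and C1=CH2 comes from a ketone.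
- The eight-membered ring is cut back to a cyclohexanone: C10 and C7 are methyl propiolate inserted into the C1–C6 bond of a regiodefined silyl enol ether. C5–C11 is cut as a Mukaiyama–Michael addition.
- Forward: cyclohexenone → quaternary C5 → ring 6 → 8 → enone → [2+2] → methylidene and side chain → Zn/heat, ring 8 → 10.
- Stereochemistry: C4 from an organocatalytic Michael addition; C5 by addition anti to the C4 methyl; C12 by CBS reduction; the acyl centre from (R)-2-methylbutanoic acid; both diene geometries from conrotation of the trans-fused cyclobutene.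

Key step: step 14

Remark: the acyl group in the target SMILES is (R)-2-methylbutanoyl; the acid is taken as the commercial single enantiomer.
Remark: 17–25 are carried as mixtures of CHCl epimers; their SMILES show one of the two acceptable trans-fused diastereomers with the CHCl centres left open, since C7–C10 all become sp2 in step 14.

**Step 1**
Reactants: 1 propanal; 2 methyl vinyl ketone
Product: 3 (R)-2-methyl-5-oxohexanal
Conditions: (S)-α,α-diphenylprolinol methyl ether (5 mol%), ethyl 3,4-dihydroxybenzoate (20 mol%), neat, 4 °C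
Reagents that add atoms: none
Why: Enamine-catalysed Michael addition of the aldehyde to the enone, in which the diarylmethyl group of the (S)-pyrrolidine shields one face of the (E)-enamine so that the (R) α-methyl centre (future C4) should be set.

**Step 2**
Reactants: 3 (R)-2-methyl-5-oxohexanal
Product: 4 (R)-4-methylcyclohex-2-en-1-one
Conditions: 0.1 M aq. KOH, n-Bu4NOH (cat.), Et2O–THF, reflux, short contact time
Reagents that add atoms: none
Why: Intramolecular aldol condensation (6-enolexo) of the methyl-ketone enolate onto the aldehyde; the stereocentre becomes the γ-carbon of the enone, and dilute base limits α-epimerisation before ring closure.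

**Step 3**
Reactants: 4 (R)-4-methylcyclohex-2-en-1-one
Product: 6 (R)-3,4-dimethylcyclohex-2-en-1-one, via 3,4-trans TMS enol ether 5 (not isolated)
Conditions: MeMgBr, CuBr·SMe2 (5 mol%), TMSCl, DMPU, THF, −78 °C; then Pd(OAc)2 (1.05 equiv), MeCN, rt
Reagents that add atoms: methylmagnesium bromide, C[Mg]Br
Why: Copper-catalysed conjugate methylation with silyl trapping, then Saegusa–Ito dehydrosilylation, re-creates the enone with the new methyl on C5; the transient C5 centre of 5 is erased and C4 is untouched.

**Step 4**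
Reactants: 6 (R)-3,4-dimethylcyclohex-2-en-1-one; 7 1-(tert-butyldimethylsilyloxy)-1-methoxyethene
Product: 8 methyl 2-[(1S,6R)-3-(tert-butyldimethylsilyloxy)-1,6-dimethylcyclohex-2-en-1-yl]acetate
Conditions: Tf2NH (2 mol%), CH2Cl2, −78 °C
Reagents that add atoms: none
Why: Mukaiyama–Michael addition under silylium catalysis with silyl transfer; the ketene acetal should attack the β-carbon anti to the C4 methyl (axial attack), setting quaternary C5 with CH2CO2Me trans to the C4 methyl (the two methyls cis) and leaving the enol ether regiodefined toward C6.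

**Step 5**
Reactants: 8 methyl 2-[(1S,6R)-3-(tert-butyldimethylsilyloxy)-1,6-dimethylcyclohex-2-en-1-yl]acetate; 9 methyl propiolate
Product: 11 methyl (5R,6S,7Z)-6-(2-methoxy-2-oxoethyl)-5,6-dimethyl-2-oxocyclooct-7-ene-1-carboxylate, via 1-siloxybicyclo[4.2.0]oct-7-ene ester 10 (not isolated)
Conditions: EtAlCl2 (20 mol%), CH2Cl2, −78 °C; then TBAF, THF, −20 °C, AcOH quench
Reagents that add atoms: none
Why: Lewis-acid-promoted stepwise [2+2] of the silyl enol ether with the ynoate (C6–C7, then C1–C10) gives the siloxycyclobutene ester, and fluoride converts it into an alkoxide that cleaves the C1–C6 bond (retro-aldol-type, oxyanion-accelerated cyclobutene opening), a two-carbon ring expansion 6 → 8; the C1/C6 centres of 10 vanish and C10 of 11 is a labile β-keto ester carbon.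

**Step 6**
Reactants: 11
Product: 12 methyl (5R,6S)-6-(2-methoxy-2-oxoethyl)-5,6-dimethyl-2-oxocyclooctane-1-carboxylate
Conditions: H2 (1 atm), 10% Pd/C, EtOAc, rt
Reagents that add atoms: none
Why: Heterogeneous hydrogenation of the only C=C (C6=C7), so that the ring alkene can next be placed regiospecifically at C7=C10.

**Step 7**
Reactants: 12
Product: 15 methyl (4S,5R)-4-(2-methoxy-2-oxoethyl)-4,5-dimethyl-8-oxocyclooct-1-ene-1-carboxylate, via α-phenylselanyl keto ester 13 (not isolated), via selenoxide 14 (not isolated)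
Conditions: PhSeCl, pyridine, CH2Cl2, 0 °C; then 30% H2O2, 0 °C → rt
Reagents that add atoms: none
Why: α-Selenenylation of the β-keto ester followed by selenoxide syn-elimination, which can only use a C7–H (C1 is a carbonyl carbon), should give the ring-cis 2-carbomethoxycyclooct-2-enone; it is used at once to avoid tautomerisation.

**Step 8**
Reactants: 15; 16 (Z)-1,2-dichloroethene
Product: 17 methyl (5R,6S)-9,10-dichloro-6-(2-methoxy-2-oxoethyl)-5,6-dimethyl-2-oxobicyclo[6.2.0]decane-1-carboxylate (trans-fused)
Conditions: hν (λ ≥ 350 nm, Pyrex), 16 (20 equiv), CH2Cl2, −30 °C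
Reagents that add atoms: none
Why: Enone–alkene [2+2] photocycloaddition with dichloroethene as acetylene equivalent; the eight-membered enone triplet relaxes toward a twisted (E)-like geometry, so closure should give mainly the trans 4/8 ring fusion (H on C7 anti to the C10 ester), the only stereochemical feature that matters here.

**Step 9**
Reactants: 17
Product: 18 methyl (5R,6S)-9,10-dichloro-6-(2-methoxy-2-oxoethyl)-5,6-dimethyl-2-methylidenebicyclo[6.2.0]decane-1-carboxylate
Conditions: Ph3PCH3Br (slight excess over base), KOt-Bu, THF, 0 → 45 °C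
Reagents that add atoms: methyltriphenylphosphonium bromide, C[P+](c1ccccc1)(c1ccccc1)c1ccccc1.[Br-]
Why: Wittig methylenation of the only ketone (C1), which cannot enolise toward the quaternary C10; the esters are far less reactive toward the ylide at this temperature.

**Step 10**
Reactants: 18
Product: 19 methyl (5R,6S)-9,10-dichloro-6-{2-[methoxy(methyl)amino]-2-oxoethyl}-5,6-dimethyl-2-methylidenebicyclo[6.2.0]decane-1-carboxylate
Conditions: MeNH(OMe)·HCl, i-PrMgCl, THF, −20 → 0 °C; aq. HCl work-up
Reagents that add atoms: N,O-dimethylhydroxylamine hydrochloride, CNOC.Cl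
Why: Weinreb aminolysis with the magnesium amide should occur at the primary-alkyl side-chain ester, because the C10 ester sits on a fully substituted cyclobutane carbon and is much more hindered.

**Step 11**
Reactants: 19; 20 3-bromofuran
Product: 21 methyl (5R,6S)-9,10-dichloro-6-[2-(furan-3-yl)-2-oxoethyl]-5,6-dimethyl-2-methylidenebicyclo[6.2.0]decane-1-carboxylate
Conditions: 20, n-BuLi, THF, −78 °C; then 19, −78 °C; H2O quench
Reagents that add atoms: none
Why: Weinreb ketone synthesis; 3-furyllithium (Br/Li exchange kept at −78 °C to avoid isomerisation to the 2-lithio species) adds once because of the chelated tetrahedral intermediate, and the hindered C10 ester should not react.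

**Step 12**
Reactants: 21
Product: 22 methyl (5R,6S)-9,10-dichloro-6-[(2R)-2-(furan-3-yl)-2-hydroxyethyl]-5,6-dimethyl-2-methylidenebicyclo[6.2.0]decane-1-carboxylate
Conditions: (S)-2-methyl-CBS-oxazaborolidine (0.5 equiv), catecholborane, toluene, −78 °C
Reagents that add atoms: none
Why: CBS reduction; with furyl as the large group the (S)-oxazaborolidine should give the (R)-carbinol at C12 (same sense as acetophenone to (R)-1-phenylethanol), and catecholborane at −78 °C leaves the 1,1-disubstituted alkene alone.

**Step 13**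
Reactants: 22; 23 (R)-2-methylbutanoic acid
Product: 24 methyl (5R,6S)-9,10-dichloro-6-[(2R)-2-(furan-3-yl)-2-{[(2R)-2-methylbutanoyl]oxy}ethyl]-5,6-dimethyl-2-methylidenebicyclo[6.2.0]decane-1-carboxylate
Conditions: EDC·HCl, DMAP (0.2 equiv), CH2Cl2, 0 °C → rt
Reagents that add atoms: none
Why: Steglich esterification with retention at C12; low temperature and catalytic DMAP limit epimerisation of the α-centre of the acid.

**Step 14**
Reactants: 24
Product: 26 CNP0305973.1, via trans-fused bicyclo[6.2.0]dec-9-ene 25 (not isolated)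
Conditions: Zn–Cu couple, 2,6-lutidine, THF–EtOH (4:1), 60 °C; filter; then toluene, 95 °C
Reagents that add atoms: none
Why: Zinc removes the two chlorines by reductive 1,2-elimination to give the trans-fused bicyclo[6.2.0]dec-9-ene 25, whose thermally allowed conrotatory 4π-electrocyclic ring opening breaks the strained C7–C10 fusion bond and merges the four- and eight-membered rings into the ten-membered ring with the C7=C8–C9=C10 diene. The closest known reaction types are the thermolysis of cyclobutenes fused to medium rings (bicyclo[n.2.0]alkenes to ring-enlarged cycloalka-1,3-dienes, the second half of the enamine/ynoate two-carbon ring enlargement) and the dichloroethene-photoadduct/zinc route to cyclobutenes. No ring is closed and no stereocentre is made: the ten-membered ring arises by σ-bond fission alone (8 → 10), and the four stereocentres C7–C10 are erased, so every CHCl epimer and both trans-fused diastereomers converge on one product. Both alkene geometries follow from orbital symmetry: with the ring bonds C10–C1 and C7–C6 on opposite faces of the cyclobutene, conrotation turns them both inward (C7=C8 Z, and C1 cis to C8 across C9=C10, as required) or both outward. The inward sense is secured by the six-atom tether C1–C6, which cannot span a trans,trans-diene without severe strain, so any trans,trans-triene formed should reclose and the cis,cis-triene is the thermodynamic sink; relief of cyclobutene strain and conjugation with the ester drive the reaction. The temperature is kept near 95 °C because the product contains the hexatriene CH2=C1–C10=C9–C8=C7, whose 6π-electrocyclisation is disfavoured by the inward C6 substituent and the twisted ring but is not excluded.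

**Compound list**

1 | propanal | CCC=O | starting material
2 | methyl vinyl ketone (but-3-en-2-one) | CC(=O)C=C | starting material
3 | (R)-2-methyl-5-oxohexanal | CC(=O)CC[C@@H](C)C=O | intermediate
4 | (R)-4-methylcyclohex-2-en-1-one | O=C1CC[C@@H](C)C=C1 | intermediate
5 | trimethyl{[(3S,4R)-3,4-dimethylcyclohex-1-en-1-yl]oxy}silane (3,4-trans; formed in situ) | C[Si](C)(C)OC1=C[C@@H](C)[C@H](C)CC1 | intermediate
6 | (R)-3,4-dimethylcyclohex-2-en-1-one | O=C1CC[C@@H](C)C(C)=C1 | intermediate
7 | 1-(tert-butyldimethylsilyloxy)-1-methoxyethene | C=C(OC)O[Si](C)(C)C(C)(C)C | starting material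
8 | methyl 2-[(1S,6R)-3-(tert-butyldimethylsilyloxy)-1,6-dimethylcyclohex-2-en-1-yl]acetate | CC(C)(C)[Si](C)(C)OC1=C[C@@](C)(CC(=O)OC)[C@H](C)CC1 | intermediate
9 | methyl propiolate | C#CC(=O)OC | starting material
10 | methyl (4R,5S)-1-(tert-butyldimethylsilyloxy)-5-(2-methoxy-2-oxoethyl)-4,5-dimethylbicyclo[4.2.0]oct-7-ene-8-carboxylate (cis-fused, either face; formed in situ) | CC(C)(C)[Si](C)(C)OC12CC[C@@H](C)[C@](C)(CC(=O)OC)C1C=C2C(=O)OC | intermediate
11 | methyl (5R,6S,7Z)-6-(2-methoxy-2-oxoethyl)-5,6-dimethyl-2-oxocyclooct-7-ene-1-carboxylate (C1 epimers/enol) | COC(=O)C1/C=C\[C@@](C)(CC(=O)OC)[C@H](C)CCC1=O | intermediate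
12 | methyl (5R,6S)-6-(2-methoxy-2-oxoethyl)-5,6-dimethyl-2-oxocyclooctane-1-carboxylate (C1 epimers/enol) | COC(=O)C1CC[C@@](C)(CC(=O)OC)[C@H](C)CCC1=O | intermediate
13 | methyl (5R,6S)-6-(2-methoxy-2-oxoethyl)-5,6-dimethyl-2-oxo-1-(phenylselanyl)cyclooctane-1-carboxylate (formed in situ) | COC(=O)C1([Se]c2ccccc2)CC[C@@](C)(CC(=O)OC)[C@H](C)CCC1=O | intermediate
14 | selenoxide of 13 (formed in situ) | COC(=O)C1([Se](=O)c2ccccc2)CC[C@@](C)(CC(=O)OC)[C@H](C)CCC1=O | intermediate
15 | methyl (4S,5R)-4-(2-methoxy-2-oxoethyl)-4,5-dimethyl-8-oxocyclooct-1-ene-1-carboxylate (ring-cis alkene) | COC(=O)/C1=C/C[C@@](C)(CC(=O)OC)[C@H](C)CCC1=O | intermediate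
16 | (Z)-1,2-dichloroethene | Cl/C=C\Cl | starting material
17 | methyl (5R,6S)-9,10-dichloro-6-(2-methoxy-2-oxoethyl)-5,6-dimethyl-2-oxobicyclo[6.2.0]decane-1-carboxylate (trans-fused) | O=C1CC[C@@H](C)[C@](C)(CC(=O)OC)C[C@H]2C(Cl)C(Cl)[C@]12C(=O)OC | intermediate
18 | methyl (5R,6S)-9,10-dichloro-6-(2-methoxy-2-oxoethyl)-5,6-dimethyl-2-methylidenebicyclo[6.2.0]decane-1-carboxylate (trans-fused) | C=C1CC[C@@H](C)[C@](C)(CC(=O)OC)C[C@H]2C(Cl)C(Cl)[C@]12C(=O)OC | intermediate
19 | methyl (5R,6S)-9,10-dichloro-6-{2-[methoxy(methyl)amino]-2-oxoethyl}-5,6-dimethyl-2-methylidenebicyclo[6.2.0]decane-1-carboxylate (trans-fused) | C=C1CC[C@@H](C)[C@](C)(CC(=O)N(C)OC)C[C@H]2C(Cl)C(Cl)[C@]12C(=O)OC | intermediate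
20 | 3-bromofuran | Brc1ccoc1 | starting material
21 | methyl (5R,6S)-9,10-dichloro-6-[2-(furan-3-yl)-2-oxoethyl]-5,6-dimethyl-2-methylidenebicyclo[6.2.0]decane-1-carboxylate (trans-fused) | C=C1CC[C@@H](C)[C@](C)(CC(=O)c3ccoc3)C[C@H]2C(Cl)C(Cl)[C@]12C(=O)OC | intermediate
22 | methyl (5R,6S)-9,10-dichloro-6-[(2R)-2-(furan-3-yl)-2-hydroxyethyl]-5,6-dimethyl-2-methylidenebicyclo[6.2.0]decane-1-carboxylate (trans-fused) | C=C1CC[C@@H](C)[C@](C)(C[C@@H](O)c3ccoc3)C[C@H]2C(Cl)C(Cl)[C@]12C(=O)OC | intermediate
23 | (R)-2-methylbutanoic acid | CC[C@@H](C)C(=O)O | starting material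
24 | methyl (5R,6S)-9,10-dichloro-6-[(2R)-2-(furan-3-yl)-2-{[(2R)-2-methylbutanoyl]oxy}ethyl]-5,6-dimethyl-2-methylidenebicyclo[6.2.0]decane-1-carboxylate (trans-fused) | C=C1CC[C@@H](C)[C@](C)(C[C@@H](OC(=O)[C@H](C)CC)c3ccoc3)C[C@H]2C(Cl)C(Cl)[C@]12C(=O)OC | intermediate
25 | methyl (5R,6S)-6-[(2R)-2-(furan-3-yl)-2-{[(2R)-2-methylbutanoyl]oxy}ethyl]-5,6-dimethyl-2-methylidenebicyclo[6.2.0]dec-9-ene-1-carboxylate (trans-fused; formed in situ) | C=C1CC[C@@H](C)[C@](C)(C[C@@H](OC(=O)[C@H](C)CC)c3ccoc3)C[C@H]2C=C[C@]12C(=O)OC | intermediate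
26 | CNP0305973.1, methyl (1E,3Z,6S,7R)-6-[(2R)-2-(furan-3-yl)-2-{[(2R)-2-methylbutanoyl]oxy}ethyl]-6,7-dimethyl-10-methylidenecyclodeca-1,3-diene-1-carboxylate | C=C1CC[C@@H](C)[C@](C)(C[C@@H](OC(=O)[C@H](C)CC)c2ccoc2)C/C=C\C=C/1C(=O)OC | target

**Step count and risks**

Total step count: 14. Longest linear sequence: 14 steps (1 → 26).

Steps most likely to fail:

1. Step 14 (key step). What may go wrong: opening of cis-fused material leaves a trans double bond at C7=C8; prolonged heating may also cause 6π-electrocyclisation of the triene or solvolysis at C12. Fallback: set out from 24 containing this cis-fused material, run the zinc dechlorination and the thermolysis at the lowest temperature that consumes the cyclobutene, and accept the 7E isomer, methyl (1E,3E,6S,7R)-6-[(2R)-2-(furan-3-yl)-2-{[(2R)-2-methylbutanoyl]oxy}ethyl]-6,7-dimethyl-10-methylidenecyclodeca-1,3-diene-1-carboxylate F1. F1 is then equilibrated with catalytic iodine (5 mol%, benzene, visible light, rt), the usual way to relax polyene geometry to the thermodynamic isomer, here driven by the strain of a trans double bond in the ten-membered ring. This returns to the route at 26.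

2. Step 8. What may go wrong: unproductive E/Z relaxation of the excited enone followed by dimerisation or photodeconjugation instead of cross-addition, or closure to the cis ring fusion. Fallback (ground-state polar [2+2] plus sulfoxide elimination instead of photochemistry): set out from 15. EtAlCl2-promoted stepwise [2+2] with phenyl vinyl sulfide (CH2 terminus to C7, thionium carbon to C10) should give methyl (5R,6S)-6-(2-methoxy-2-oxoethyl)-5,6-dimethyl-2-oxo-10-(phenylsulfanyl)bicyclo[6.2.0]decane-1-carboxylate F2. The sulfide is then carried through the operations of steps 9–13 in place of the two chlorines: Wittig methylenation to the 2-methylidene diester F3, Weinreb aminolysis to the amide F4, 3-furyllithium to the furyl ketone F5, CBS reduction to the (R)-carbinol F6, and esterification with 23 to the sulfide ester F7. NaIO4 (MeOH–H2O, 0 °C) gives the sulfoxide F8, and heating (toluene, 100 °C, trimethyl phosphite as sulfenic acid trap) eliminates PhSOH toward C8–H. Trans-fused material gives 25 and so returns to the route at 26. Cis-fused material gives the cis-fused bicyclo[6.2.0]dec-9-ene F9, which opens to F1 and is brought to 26 by the iodine isomerisation above.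

3. Step 5. What may go wrong: slow bond formation at the neopentyl enol-ether carbon C6, leading to silyl loss, open-chain Michael-type addition without ring closure, or oligomerisation of the ynoate. Fallback (alkene acceptor plus elimination instead of an alkyne acceptor): set out from 8. The same Lewis-acid-promoted [2+2] is run with methyl 2-chloroacrylate, an acrylate acceptor of the type for which this cycloaddition is best established, to give methyl (4R,5S)-8-chloro-1-(tert-butyldimethylsilyloxy)-5-(2-methoxy-2-oxoethyl)-4,5-dimethylbicyclo[4.2.0]octane-8-carboxylate F10. DBU (toluene, 60 °C) then removes HCl toward C7 (C1 has no hydrogen) to give the cyclobutene 10, which is treated with fluoride as in step 5; the route is rejoined at 10.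

**Further compounds**

F1 | step 14 | methyl (1E,3E,6S,7R)-6-[(2R)-2-(furan-3-yl)-2-{[(2R)-2-methylbutanoyl]oxy}ethyl]-6,7-dimethyl-10-methylidenecyclodeca-1,3-diene-1-carboxylate | C=C1CC[C@@H](C)[C@](C)(C[C@@H](OC(=O)[C@H](C)CC)c2ccoc2)C\C=C\C=C/1C(=O)OC
F2 | step 8 | methyl (5R,6S)-6-(2-methoxy-2-oxoethyl)-5,6-dimethyl-2-oxo-10-(phenylsulfanyl)bicyclo[6.2.0]decane-1-carboxylate (ring fusion unassigned) | O=C1CC[C@@H](C)[C@](C)(CC(=O)OC)CC2CC(Sc3ccccc3)C12C(=O)OC
F3 | step 8 | methyl (5R,6S)-6-(2-methoxy-2-oxoethyl)-5,6-dimethyl-2-methylidene-10-(phenylsulfanyl)bicyclo[6.2.0]decane-1-carboxylate | C=C1CC[C@@H](C)[C@](C)(CC(=O)OC)CC2CC(Sc3ccccc3)C12C(=O)OC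
F4 | step 8 | methyl (5R,6S)-6-{2-[methoxy(methyl)amino]-2-oxoethyl}-5,6-dimethyl-2-methylidene-10-(phenylsulfanyl)bicyclo[6.2.0]decane-1-carboxylate | C=C1CC[C@@H](C)[C@](C)(CC(=O)N(C)OC)CC2CC(Sc3ccccc3)C12C(=O)OC
F5 | step 8 | methyl (5R,6S)-6-[2-(furan-3-yl)-2-oxoethyl]-5,6-dimethyl-2-methylidene-10-(phenylsulfanyl)bicyclo[6.2.0]decane-1-carboxylate | C=C1CC[C@@H](C)[C@](C)(CC(=O)c3ccoc3)CC2CC(Sc3ccccc3)C12C(=O)OC
F6 | step 8 | methyl (5R,6S)-6-[(2R)-2-(furan-3-yl)-2-hydroxyethyl]-5,6-dimethyl-2-methylidene-10-(phenylsulfanyl)bicyclo[6.2.0]decane-1-carboxylate | C=C1CC[C@@H](C)[C@](C)(C[C@@H](O)c3ccoc3)CC2CC(Sc3ccccc3)C12C(=O)OC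
F7 | step 8 | methyl (5R,6S)-6-[(2R)-2-(furan-3-yl)-2-{[(2R)-2-methylbutanoyl]oxy}ethyl]-5,6-dimethyl-2-methylidene-10-(phenylsulfanyl)bicyclo[6.2.0]decane-1-carboxylate | C=C1CC[C@@H](C)[C@](C)(C[C@@H](OC(=O)[C@H](C)CC)c3ccoc3)CC2CC(Sc3ccccc3)C12C(=O)OC
F8 | step 8 | sulfoxide of F7 (10-benzenesulfinyl) | C=C1CC[C@@H](C)[C@](C)(C[C@@H](OC(=O)[C@H](C)CC)c3ccoc3)CC2CC(S(=O)c3ccccc3)C12C(=O)OC
F9 | step 8 | cis-fused diastereomer of 25 | C=C1CC[C@@H](C)[C@](C)(C[C@@H](OC(=O)[C@H](C)CC)c3ccoc3)C[C@H]2C=C[C@@]12C(=O)OC
F10 | step 5 | methyl (4R,5S)-8-chloro-1-(tert-butyldimethylsilyloxy)-5-(2-methoxy-2-oxoethyl)-4,5-dimethylbicyclo[4.2.0]octane-8-carboxylate | CC(C)(C)[Si](C)(C)OC12CC[C@@H](C)[C@](C)(CC(=O)OC)C1CC2(Cl)C(=O)OC
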